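**Retrosynthetic overview**

1. Target 24 ⇐ 23 (desilylation) ⇐ 22 (diimide reduction of both alkenes) ⇐ 20 (cross-metathesis of the C5 allyl group with 1-heptene).
2. 20 ⇐ triene 18 by disconnection of C7=C8. The only stereocentre, C5 of the 5,6,7,8-tetrahydroquinolin-4-one, carries two three-carbon arms (ring carbons C6–C7 and C1′–C3′ of the octyl chain). A diallylmethine on C4a beside a vinyl group on C8a is therefore a prochiral equivalent, and one metathesis ring closure builds the carbocycle and fixes C5.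
3. 18 ⇐ kojic acid 1: its CH2OH becomes the vinyl group (C8); its C3–H position (C4a) is iodinated, formylated and allylated twice (Grignard, then Hosomi–Sakurai); its C6–H is hydroxymethylated (C2–CH2OH); the 5-OH is methylated; the ring O is exchanged for N–OMe.
4. Ring order: pyranone (from kojic acid) → N-methoxypyridin-4-one (step 4) → cyclohexene ring by metathesis (step 13).

Key step: step 13

Assumption: the sense of induction of a chiral Mo alkylidene on this new triene cannot be predicted with certainty. The route is written with the (S)-biphenolate complex; if a trial with both antipodes shows that it leads to the (5S) series, the (R)-complex is used instead.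

Abbreviations: TBS = tert-butyldimethylsilyl, TBDPS = tert-butyldiphenylsilyl. Pyridone locants: N1, C2 (carbon from the kojic CH2OH side), C3, C4 (C=O), C5 (OMe), C6.

**Route**

Step 1
Reactants: 1 kojic acid
Product: 2 5-hydroxy-2-[(TBS-oxy)methyl]-4H-pyran-4-one
Conditions: TBSCl (1.1 equiv), imidazole (2.2 equiv), DMF, 0 °C → rt; aqueous work-up
Reagents that add atoms: tert-butyldimethylsilyl chloride, CC(C)(C)[Si](C)(C)Cl
Why: Silyl chloride/imidazole silylation goes to the primary alcohol, and any silyl ether formed at the acidic enol oxygen is hydrolysed during aqueous work-up.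

Step 2
Reactants: 2 5-hydroxy-2-[(TBS-oxy)methyl]-4H-pyran-4-one; 3 formaldehyde
Product: 4 3-hydroxy-2-(hydroxymethyl)-6-[(TBS-oxy)methyl]-4H-pyran-4-one
Conditions: 37% aq. HCHO (1.2 equiv), NaOH (1.05 equiv), MeOH–H2O, rt; AcOH to pH 6
Reagents that add atoms: none
Why: Base-mediated hydroxymethylation (aldol-type addition of the oxido-pyranone to formaldehyde) takes place at the only ring carbon ortho to the enolate oxygen, and a primary TBS ether tolerates dilute aqueous base at room temperature.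

Step 3
Reactants: 4 3-hydroxy-2-(hydroxymethyl)-6-[(TBS-oxy)methyl]-4H-pyran-4-one
Product: 5 2-(hydroxymethyl)-3-methoxy-6-[(TBS-oxy)methyl]-4H-pyran-4-one
Conditions: MeI (1.5 equiv), K2CO3 (1.5 equiv), acetone, 50 °C
Reagents that add atoms: iodomethane, CI
Why: Williamson methylation in which carbonate deprotonates only the enolic hydroxyl, so the primary alcohol stays free.

Step 4
Reactants: 5 2-(hydroxymethyl)-3-methoxy-6-[(TBS-oxy)methyl]-4H-pyran-4-one; 6 O-methylhydroxylamine hydrochloride
Product: 7 6-(hydroxymethyl)-1,5-dimethoxy-2-[(TBS-oxy)methyl]pyridin-4(1H)-one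
Conditions: MeONH2·HCl (3 equiv), pyridine, 90 °C
Reagents that add atoms: none
Why: Pyranone-to-pyridone exchange by conjugate addition of the alkoxyamine, ring opening and recyclisation with loss of water, the standard way from 3-alkoxypyran-4-ones to N-substituted pyridin-4-ones, with pyridine buffering the HCl so that the TBS ether is kept.

Step 5
Reactants: 7 6-(hydroxymethyl)-1,5-dimethoxy-2-[(TBS-oxy)methyl]pyridin-4(1H)-one
Product: 8 6-[(TBDPS-oxy)methyl]-1,5-dimethoxy-2-[(TBS-oxy)methyl]pyridin-4(1H)-one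
Conditions: TBDPSCl (1.2 equiv), imidazole (2.5 equiv), DMF, rt
Reagents that add atoms: tert-butyldiphenylsilyl chloride, CC(C)(C)[Si](Cl)(c1ccccc1)c1ccccc1
Why: Routine silylation of the remaining primary alcohol, with TBDPS chosen as the permanent group because it outlasts the mild acid that later removes TBS and tolerates BF3 at low temperature.

Step 6
Reactants: 8 6-[(TBDPS-oxy)methyl]-1,5-dimethoxy-2-[(TBS-oxy)methyl]pyridin-4(1H)-one
Product: 9 3-iodo-6-[(TBDPS-oxy)methyl]-1,5-dimethoxy-2-[(TBS-oxy)methyl]pyridin-4(1H)-one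
Conditions: NIS (1.1 equiv), MeCN, rt, dark
Reagents that add atoms: N-iodosuccinimide, O=C1CCC(=O)N1I
Why: Electrophilic iodination at the only ring C–H (C3), the nucleophilic β-carbon of the vinylogous amide.

Step 7
Reactants: 9 3-iodo-6-[(TBDPS-oxy)methyl]-1,5-dimethoxy-2-[(TBS-oxy)methyl]pyridin-4(1H)-one
Product: 11 6-[(TBDPS-oxy)methyl]-1,5-dimethoxy-4-oxo-2-[(TBS-oxy)methyl]-1,4-dihydropyridine-3-carbaldehyde, via 3-pyridonylmagnesium chloride 10 (not isolated)
Conditions: i-PrMgCl·LiCl (1.2 equiv), THF, −40 °C, 30 min; DMF (4 equiv), −40 → 0 °C; aq. NH4Cl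
Reagents that add atoms: isopropylmagnesium chloride–lithium chloride, CC(C)[Mg]Cl.[Li]Cl; N,N-dimethylformamide, CN(C)C=O
Why: Iodine–magnesium exchange with the turbo-Grignard reagent at low temperature gives the 3-magnesiated pyridone without harm to the silyl ethers or the N–OMe group, and Bouveault formylation with DMF delivers the aldehyde.

Step 8
Reactants: 11 6-[(TBDPS-oxy)methyl]-1,5-dimethoxy-4-oxo-2-[(TBS-oxy)methyl]-1,4-dihydropyridine-3-carbaldehyde; 12 allylmagnesium bromide
Product: 13 racemic 3-(1-hydroxybut-3-en-1-yl)-6-[(TBDPS-oxy)methyl]-1,5-dimethoxy-2-[(TBS-oxy)methyl]pyridin-4(1H)-one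
Conditions: allylMgBr (1.3 equiv), THF, −78 °C; aq. NH4Cl
Reagents that add atoms: none
Why: Grignard 1,2-addition to the aldehyde, which is far more electrophilic than the vinylogous-amide ring carbonyl; the carbinol centre is racemic and is erased in step 9.

Step 9
Reactants: 13 racemic 3-(1-hydroxybut-3-en-1-yl)-6-[(TBDPS-oxy)methyl]-1,5-dimethoxy-2-[(TBS-oxy)methyl]pyridin-4(1H)-one; 14 allyltrimethylsilane
Product: 15 3-(hepta-1,6-dien-4-yl)-6-[(TBDPS-oxy)methyl]-1,5-dimethoxy-2-[(TBS-oxy)methyl]pyridin-4(1H)-one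
Conditions: allylSiMe3 (4 equiv), BF3·OEt2 (2 equiv), CH2Cl2, −78 → −30 °C
Reagents that add atoms: none
Why: Hosomi–Sakurai-type SN1 substitution in which the carbinol ionises to a cation stabilised by the ring nitrogen through C2=C3 (a vinylogous N-alkoxyiminium ion) and is trapped by the allylsilane, giving the achiral diallylmethine.

Step 10
Reactants: 15 3-(hepta-1,6-dien-4-yl)-6-[(TBDPS-oxy)methyl]-1,5-dimethoxy-2-[(TBS-oxy)methyl]pyridin-4(1H)-one
Product: 16 3-(hepta-1,6-dien-4-yl)-2-(hydroxymethyl)-6-[(TBDPS-oxy)methyl]-1,5-dimethoxypyridin-4(1H)-one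
Conditions: camphorsulfonic acid (0.1 equiv), MeOH–CH2Cl2 1:1, 0 °C
Reagents that add atoms: none
Why: Acid-catalysed methanolysis removes a primary TBS ether much faster than a primary TBDPS ether, so only the hydroxymethyl group that is to become the vinyl group is set free.

Step 11
Reactants: 16 3-(hepta-1,6-dien-4-yl)-2-(hydroxymethyl)-6-[(TBDPS-oxy)methyl]-1,5-dimethoxypyridin-4(1H)-one
Product: 17 3-(hepta-1,6-dien-4-yl)-6-[(TBDPS-oxy)methyl]-1,5-dimethoxy-4-oxo-1,4-dihydropyridine-2-carbaldehyde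
Conditions: Dess–Martin periodinane (1.3 equiv), CH2Cl2, rt
Reagents that add atoms: none
Why: Dess–Martin oxidation stops at the aldehyde and leaves the terminal alkenes, the silyl ether and the N–OMe group untouched.

Step 12
Reactants: 17 3-(hepta-1,6-dien-4-yl)-6-[(TBDPS-oxy)methyl]-1,5-dimethoxy-4-oxo-1,4-dihydropyridine-2-carbaldehyde
Product: 18 3-(hepta-1,6-dien-4-yl)-6-[(TBDPS-oxy)methyl]-1,5-dimethoxy-2-vinylpyridin-4(1H)-one
Conditions: Ph3PCH3Br (1.5 equiv), KHMDS (1.4 equiv), THF, 0 °C; then 17, −78 → 0 °C; product kept cold with BHT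
Reagents that add atoms: methyltriphenylphosphonium bromide, C[P+](c1ccccc1)(c1ccccc1)c1ccccc1.[Br-]
Why: Wittig methylenation of a non-enolisable aldehyde, in which the ylide does not attack the unreactive pyridone carbonyl.

Step 13
Reactants: 18 3-(hepta-1,6-dien-4-yl)-6-[(TBDPS-oxy)methyl]-1,5-dimethoxy-2-vinylpyridin-4(1H)-one
Product: 20 (5R)-5-allyl-2-[(TBDPS-oxy)methyl]-1,3-dimethoxy-5,6-dihydroquinolin-4(1H)-one, via cyclopentenyl vinylpyridone 19 (not isolated)
Conditions: Mo(=N-2,6-i-Pr2C6H3)(=CHCMe2Ph)[(S)-3,3′-di-tert-butyl-5,5′,6,6′-tetramethylbiphenyl-2,2′-diolate] (10 mol%), C6H6 (0.05 M), sealed vessel, 22 → 50 °C; stopped when 18 and 19 are consumed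
Reagents that add atoms: none
Why: The Mo alkylidene exchanges onto the terminal arm alkenes and closes rings through metallacyclobutanes with loss of ethylene (Chauvin mechanism); the closest known reactions are Mo-catalysed desymmetrising ring-closing metathesis of prochiral trienes and the asymmetric ring-opening/ring-closing metathesis of Cs-symmetric cyclopent-3-enyl substrates that carry a tethered terminal alkene. The two arms can also close on each other, and this five-membered closure should be the fastest event, so the achiral cyclopentene 19 is treated as an intermediate and not as a loss: the ethylene kept in the sealed vessel supplies Mo=CH2, which loads onto the vinyl group, and the resulting pyridonyl alkylidene opens the cyclopentene intramolecularly. The six-membered carbocycle is closed by joining the vinyl CH (C8) to the inner alkene carbon of one arm (C7), which leaves an endocyclic C7=C8 bond on the C4a–C8a edge of the pyridone and the other arm as the allyl group on C5. C5 is the only new stereocentre and is fixed by the chiral biphenolate on Mo, which differentiates the two enantiotopic arms (in 19, the two enantiotopic alkene carbons) in the metallacyclobutane-forming step. The step needs six- over five-membered closure and enantiotopic-group selection: the first is secured thermodynamically, because the strained cyclopentene is reversible while the conjugated, strain-free cyclohexene is not reopened, and the second because all open-chain and cyclopentene forms are achiral and interconvert before the selective closure.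

Step 14
Reactants: 20 (5R)-5-allyl-2-[(TBDPS-oxy)methyl]-1,3-dimethoxy-5,6-dihydroquinolin-4(1H)-one; 21 1-heptene
Product: 22 (5R)-5-(oct-2-en-1-yl)-2-[(TBDPS-oxy)methyl]-1,3-dimethoxy-5,6-dihydroquinolin-4(1H)-one (E/Z mixture expected)
Conditions: RuCl2(PCy3)2(=CHPh) (5 mol%), 1-heptene (10 equiv), CH2Cl2, 40 °C
Reagents that add atoms: none
Why: Cross-metathesis of two unhindered terminal alkenes is driven to the hetero-product by excess 1-heptene, and the first-generation Ru catalyst leaves the conjugated cyclic C7=C8 alkene alone, so the ring cannot reopen towards the achiral cyclopentene and C5 is not scrambled.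

Step 15
Reactants: 22 (5R)-5-(oct-2-en-1-yl)-2-[(TBDPS-oxy)methyl]-1,3-dimethoxy-5,6-dihydroquinolin-4(1H)-one
Product: 23 (5R)-2-[(TBDPS-oxy)methyl]-1,3-dimethoxy-5-octyl-5,6,7,8-tetrahydroquinolin-4(1H)-one
Conditions: TsNHNH2 (10 equiv), NaOAc (12 equiv), DME–H2O, 85 °C
Reagents that add atoms: none
Why: Diimide generated in situ transfers H2 to both unpolarised C=C bonds without cleaving the N–O bond or the silyl ether and without touching C5.

Step 16
Reactants: 23 (5R)-2-[(TBDPS-oxy)methyl]-1,3-dimethoxy-5-octyl-5,6,7,8-tetrahydroquinolin-4(1H)-one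
Product: 24 (5R)-2-(hydroxymethyl)-1,3-dimethoxy-5-octyl-5,6,7,8-tetrahydroquinolin-4(1H)-one
Conditions: TBAF (1.5 equiv), THF, 0 °C → rt
Reagents that add atoms: none
Why: Fluoride-driven cleavage of the Si–O bond releases the primary alcohol under conditions that leave the N-methoxypyridone and the stereocentre untouched.

**Compound list**

1 | kojic acid, 5-hydroxy-2-(hydroxymethyl)-4H-pyran-4-one | OCc1cc(=O)c(O)co1 | starting material
2 | 5-hydroxy-2-[(TBS-oxy)methyl]-4H-pyran-4-one | CC(C)(C)[Si](C)(C)OCc1cc(=O)c(O)co1 | intermediate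
3 | formaldehyde | C=O | starting material
4 | 3-hydroxy-2-(hydroxymethyl)-6-[(TBS-oxy)methyl]-4H-pyran-4-one | CC(C)(C)[Si](C)(C)OCc1cc(=O)c(O)c(CO)o1 | intermediate
5 | 2-(hydroxymethyl)-3-methoxy-6-[(TBS-oxy)methyl]-4H-pyran-4-one | CC(C)(C)[Si](C)(C)OCc1cc(=O)c(OC)c(CO)o1 | intermediate
6 | O-methylhydroxylamine hydrochloride | CON.Cl | starting material
7 | 6-(hydroxymethyl)-1,5-dimethoxy-2-[(TBS-oxy)methyl]pyridin-4(1H)-one | CC(C)(C)[Si](C)(C)OCc1cc(=O)c(OC)c(CO)n1OC | intermediate
8 | 6-[(TBDPS-oxy)methyl]-1,5-dimethoxy-2-[(TBS-oxy)methyl]pyridin-4(1H)-one | CC(C)(C)[Si](C)(C)OCc1cc(=O)c(OC)c(CO[Si](c2ccccc2)(c2ccccc2)C(C)(C)C)n1OC | intermediate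
9 | 3-iodo-6-[(TBDPS-oxy)methyl]-1,5-dimethoxy-2-[(TBS-oxy)methyl]pyridin-4(1H)-one | CC(C)(C)[Si](C)(C)OCc1c(I)c(=O)c(OC)c(CO[Si](c2ccccc2)(c2ccccc2)C(C)(C)C)n1OC | intermediate
10 | 3-(chloromagnesio)-6-[(TBDPS-oxy)methyl]-1,5-dimethoxy-2-[(TBS-oxy)methyl]pyridin-4(1H)-one | CC(C)(C)[Si](C)(C)OCc1c([Mg]Cl)c(=O)c(OC)c(CO[Si](c2ccccc2)(c2ccccc2)C(C)(C)C)n1OC | intermediate
11 | 6-[(TBDPS-oxy)methyl]-1,5-dimethoxy-4-oxo-2-[(TBS-oxy)methyl]-1,4-dihydropyridine-3-carbaldehyde | CC(C)(C)[Si](C)(C)OCc1c(C=O)c(=O)c(OC)c(CO[Si](c2ccccc2)(c2ccccc2)C(C)(C)C)n1OC | intermediate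
12 | allylmagnesium bromide | C=CC[Mg]Br | starting material
13 | racemic 3-(1-hydroxybut-3-en-1-yl)-6-[(TBDPS-oxy)methyl]-1,5-dimethoxy-2-[(TBS-oxy)methyl]pyridin-4(1H)-one | CC(C)(C)[Si](C)(C)OCc1c(C(O)CC=C)c(=O)c(OC)c(CO[Si](c2ccccc2)(c2ccccc2)C(C)(C)C)n1OC | intermediate
14 | allyltrimethylsilane | C=CC[Si](C)(C)C | starting material
15 | 3-(hepta-1,6-dien-4-yl)-6-[(TBDPS-oxy)methyl]-1,5-dimethoxy-2-[(TBS-oxy)methyl]pyridin-4(1H)-one | CC(C)(C)[Si](C)(C)OCc1c(C(CC=C)CC=C)c(=O)c(OC)c(CO[Si](c2ccccc2)(c2ccccc2)C(C)(C)C)n1OC | intermediate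
16 | 3-(hepta-1,6-dien-4-yl)-2-(hydroxymethyl)-6-[(TBDPS-oxy)methyl]-1,5-dimethoxypyridin-4(1H)-one | OCc1c(C(CC=C)CC=C)c(=O)c(OC)c(CO[Si](c2ccccc2)(c2ccccc2)C(C)(C)C)n1OC | intermediate
17 | 3-(hepta-1,6-dien-4-yl)-6-[(TBDPS-oxy)methyl]-1,5-dimethoxy-4-oxo-1,4-dihydropyridine-2-carbaldehyde | O=Cc1c(C(CC=C)CC=C)c(=O)c(OC)c(CO[Si](c2ccccc2)(c2ccccc2)C(C)(C)C)n1OC | intermediate
18 | 3-(hepta-1,6-dien-4-yl)-6-[(TBDPS-oxy)methyl]-1,5-dimethoxy-2-vinylpyridin-4(1H)-one | C=Cc1c(C(CC=C)CC=C)c(=O)c(OC)c(CO[Si](c2ccccc2)(c2ccccc2)C(C)(C)C)n1OC | intermediate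
19 | 3-(cyclopent-3-en-1-yl)-6-[(TBDPS-oxy)methyl]-1,5-dimethoxy-2-vinylpyridin-4(1H)-one | C=Cc1c(C2CC=CC2)c(=O)c(OC)c(CO[Si](c3ccccc3)(c3ccccc3)C(C)(C)C)n1OC | intermediate
20 | (5R)-5-allyl-2-[(TBDPS-oxy)methyl]-1,3-dimethoxy-5,6-dihydroquinolin-4(1H)-one | C=CC[C@@H]1CC=Cc2c1c(=O)c(OC)c(CO[Si](c3ccccc3)(c3ccccc3)C(C)(C)C)n2OC | intermediate
21 | 1-heptene | C=CCCCCC | starting material
22 | (5R)-5-(oct-2-en-1-yl)-2-[(TBDPS-oxy)methyl]-1,3-dimethoxy-5,6-dihydroquinolin-4(1H)-one, E/Z mixture | CCCCCC=CC[C@@H]1CC=Cc2c1c(=O)c(OC)c(CO[Si](c3ccccc3)(c3ccccc3)C(C)(C)C)n2OC | intermediate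
23 | (5R)-2-[(TBDPS-oxy)methyl]-1,3-dimethoxy-5-octyl-5,6,7,8-tetrahydroquinolin-4(1H)-one | CCCCCCCC[C@@H]1CCCc2c1c(=O)c(OC)c(CO[Si](c3ccccc3)(c3ccccc3)C(C)(C)C)n2OC | intermediate
24 | (5R)-2-(hydroxymethyl)-1,3-dimethoxy-5-octyl-5,6,7,8-tetrahydroquinolin-4(1H)-one | CCCCCCCC[C@@H]1CCCc2c1c(=O)c(OC)c(CO)n2OC | target

**Totals**

Total step count: 16. Longest linear sequence: 16 steps (1 → 24).

**Steps most likely to fail**

Step 13. The achiral cyclopentene may be channelled into the six-membered ring only incompletely. Closure may also run through more than one pathway with different enantiotopic preference, which would lower the enantiomeric purity, and the Lewis-basic pyridone oxygen may slow the Mo catalyst. The fallback sets out from 18 and gives up catalyst control. Ring-closing/ring-rearrangement metathesis with the achiral catalyst RuCl2(SIMes)(=CH-2-i-PrOC6H4) in CH2Cl2 at 40 °C under ethylene, run until the cyclopentene is consumed, should give racemic 5-allyl-2-[(TBDPS-oxy)methyl]-1,3-dimethoxy-5,6-dihydroquinolin-4(1H)-one F1. Preparative chromatography on a chiral stationary phase then separates the enantiomers. The (5S)-5-allyl-2-[(TBDPS-oxy)methyl]-1,3-dimethoxy-5,6-dihydroquinolin-4(1H)-one F2 is set aside, and the (5R)-enantiomer is 20, where the route is rejoined.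

Step 4. The weakly nucleophilic alkoxyamine may add too slowly, and prolonged heating may then cause loss of the TBS group or O-methyl oxime formation at C4. The fallback sets out from 5 and brings in the N–O unit in two stages. Hydroxylamine hydrochloride with NaOAc in EtOH–H2O at 70 °C, the well-used exchange with the stronger nucleophile, should give 1-hydroxy-6-(hydroxymethyl)-5-methoxy-2-[(TBS-oxy)methyl]pyridin-4(1H)-one F3. Selective O-methylation of the acidic N-hydroxy group with MeI and K2CO3 in DMF at rt then returns to 7.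

Step 9. Ionisation may be too slow because BF3 binds the pyridone oxygen, the cation may lose a proton to give the conjugated diene, or it may be captured by the neighbouring silyl ether oxygen. The fallback sets out from 9 and replaces the cationic sequence by a C(sp2)–C(sp3) cross-coupling that bypasses 11 and 13. Commercial hepta-1,6-dien-4-ol is converted with CBr4 and PPh3 into 4-bromohepta-1,6-diene F4. Zinc insertion (Zn, LiCl, THF) gives hepta-1,6-dien-4-ylzinc bromide F5, and Negishi coupling with 9 (Pd(OAc)2, CPhos, THF–toluene, rt) comes back to the route at 15.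

**Further compounds**

F1 | step 13 | racemic 5-allyl-2-[(TBDPS-oxy)methyl]-1,3-dimethoxy-5,6-dihydroquinolin-4(1H)-one | C=CCC1CC=Cc2c1c(=O)c(OC)c(CO[Si](c3ccccc3)(c3ccccc3)C(C)(C)C)n2OC
F2 | step 13 | (5S)-5-allyl-2-[(TBDPS-oxy)methyl]-1,3-dimethoxy-5,6-dihydroquinolin-4(1H)-one | C=CC[C@H]1CC=Cc2c1c(=O)c(OC)c(CO[Si](c3ccccc3)(c3ccccc3)C(C)(C)C)n2OC
F3 | step 4 | 1-hydroxy-6-(hydroxymethyl)-5-methoxy-2-[(TBS-oxy)methyl]pyridin-4(1H)-one | CC(C)(C)[Si](C)(C)OCc1cc(=O)c(OC)c(CO)n1O
F4 | step 9 | 4-bromohepta-1,6-diene | BrC(CC=C)CC=C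
F5 | step 9 | hepta-1,6-dien-4-ylzinc bromide | Br[Zn]C(CC=C)CC=C
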